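**Retrosynthetic overview**

1. Numbering used throughout (friedodrimane): ring A = C1–C5 + C10 (C3 ketone, methyls on C4 and C5); ring B = C5–C10 (methyls on C8 and C9); C11 = the OCH2 carbon on C9. Late disconnections: aryl ether O–C11 (isofraxidin + neopentyl triflate), C3=O from a silyl ether, C6–C7 from an alkene.
2. Enabling feature: ring B holds four contiguous stereocentres C8, C9, C10, C5 with the oxygenated C11 on C9. With a C6=C7 double bond it is the retron of a Diels–Alder reaction between an (E)-2-methyl-2-enal (C9=C10, C11 as CHO) and an (E,E)-diene (C5=C6–C7=C8), and ring A is exactly the four-carbon tether C1–C4 from C10 to C5.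
3. Key step: Lewis-acid-promoted intramolecular Diels–Alder reaction of an open-chain (E,E,E)-trienal. It makes two C–C bonds, both carbocycles and C5, C8, C9, C10 (two quaternary) in one operation; alkene geometry and the endo rule give the relative configuration, a syn C3-OSi/C4-Me pair in the tether gives the absolute one.
4. Trienal: 4-silyloxybutanal + chiral allenylstannane from but-3-yn-2-ol (Marshall propargylation sets C3 and C4), carboalumination/cross-coupling (diene), Wittig (enal).
5. Ring order: coumarin bicycle bought intact (isofraxidin); rings B and A are both closed in step 9, ring A as the tether ring by the C5–C10 bond; no ring is formed afterwards.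

Key step: step 9

Remark: compounds 1, 4, 7, 12 and 18 are taken as commercial; C-numbers in the Why lines are the friedodrimane numbers defined above.

**Step 1**
Reactants: 1 but-3-yn-2-ol
Product: 2 but-3-yn-2-yl methanesulfonate
Conditions: MsCl, Et3N, CH2Cl2, −78 → 0 °C
Reagents that add atoms: methanesulfonyl chloride, CS(=O)(=O)Cl
Why: O-sulfonylation (mesylation) of the secondary alcohol leaves the C–O bond of the stereocentre untouched, so the configuration should be kept.

**Step 2**
Reactants: 2 but-3-yn-2-yl methanesulfonate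
Product: 3 buta-1,2-dien-1-yl(tributyl)stannane
Conditions: Bu3SnH, LiN(iPr)2, THF, 0 °C; CuBr·SMe2, −78 °C; then 2, −78 °C
Reagents that add atoms: tributyltin hydride, CCCC[SnH](CCCC)CCCC
Why: Substitution of a propargylic mesylate by a stannylcopper reagent runs anti-SN2′, so the central chirality of 2 should be transferred to the axial chirality of the allene.

**Step 3**
Reactants: 3 buta-1,2-dien-1-yl(tributyl)stannane (the enantiomer that leads to the 4S,5S alcohol); 4 4-[(tert-butyldimethylsilyl)oxy]butanal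
Product: 5 (4S,5S)-1-[(tert-butyldimethylsilyl)oxy]-5-methylhept-6-yn-4-ol
Conditions: BF3·OEt2, CH2Cl2, −78 °C; aq. NaHCO3
Reagents that add atoms: none
Why: Marshall propargylation (BF3-promoted SE2′ addition through an open, anti transition state) should give the syn homopropargylic alcohol, the allene axis setting C4 and the syn preference setting C3.

**Step 4**
Reactants: 5 (4S,5S)-1-[(tert-butyldimethylsilyl)oxy]-5-methylhept-6-yn-4-ol
Product: 6 (4S,5S)-1,4-bis[(tert-butyldimethylsilyl)oxy]-5-methylhept-6-yne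
Conditions: TBSOTf, 2,6-lutidine, CH2Cl2, 0 °C
Reagents that add atoms: tert-butyldimethylsilyl trifluoromethanesulfonate, CC(C)(C)[Si](C)(C)OS(=O)(=O)C(F)(F)F
Why: Silylation of the secondary alcohol with the silyl triflate is reliable on hindered carbinols and does not affect the alkyne or the stereocentres.

**Step 5**
Reactants: 6 (4S,5S)-1,4-bis[(tert-butyldimethylsilyl)oxy]-5-methylhept-6-yne; 7 (E)-1-bromoprop-1-ene
Product: 9 (4S,5S,6E,8E)-1,4-bis[(tert-butyldimethylsilyl)oxy]-5,6-dimethyldeca-6,8-diene, via alkenylalane 8 (not isolated)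
Conditions: Me3Al, Cp2ZrCl2 (cat.), CH2Cl2, 0 °C → rt; then 7, ZnCl2, Pd(PPh3)4 (cat.), THF, rt
Reagents that add atoms: trimethylaluminium, C[Al](C)C
Why: Negishi zirconium-catalysed syn-carboalumination puts methyl on the internal and aluminium on the terminal alkyne carbon, and the palladium/zinc cross-coupling proceeds with retention on both partners, so both diene double bonds should be E.

**Step 6**
Reactants: 9 (4S,5S,6E,8E)-1,4-bis[(tert-butyldimethylsilyl)oxy]-5,6-dimethyldeca-6,8-diene
Product: 10 (4S,5S,6E,8E)-4-[(tert-butyldimethylsilyl)oxy]-5,6-dimethyldeca-6,8-dien-1-ol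
Conditions: HF·pyridine, pyridine, THF, 0 °C
Reagents that add atoms: none
Why: Selective desilylation: the unhindered primary silyl ether should be cleaved much faster than the secondary one flanked by the C4 methyl, and the buffered medium spares the diene.

**Step 7**
Reactants: 10 (4S,5S,6E,8E)-4-[(tert-butyldimethylsilyl)oxy]-5,6-dimethyldeca-6,8-dien-1-ol
Product: 11 (4S,5S,6E,8E)-4-[(tert-butyldimethylsilyl)oxy]-5,6-dimethyldeca-6,8-dienal
Conditions: Dess–Martin periodinane, NaHCO3, CH2Cl2, 0 °C → rt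
Reagents that add atoms: none
Why: Dess–Martin oxidation of a primary alcohol is neutral and should leave the diene, the silyl ether and the remote stereocentres untouched.

**Step 8**
Reactants: 11 (4S,5S,6E,8E)-4-[(tert-butyldimethylsilyl)oxy]-5,6-dimethyldeca-6,8-dienal; 12 2-(triphenylphosphoranylidene)propanal
Product: 13 (2E,6S,7S,8E,10E)-6-[(tert-butyldimethylsilyl)oxy]-2,7,8-trimethyldodeca-2,8,10-trienal
Conditions: 12 (1.3 equiv), toluene, 60 °C
Reagents that add atoms: none
Why: Wittig olefination with the formyl-stabilised ylide should give the (E)-2-methyl-2-enal selectively, and the moderate temperature is chosen to avoid an uncatalysed cycloaddition of the product.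

**Step 9**
Reactants: 13 (2E,6S,7S,8E,10E)-6-[(tert-butyldimethylsilyl)oxy]-2,7,8-trimethyldodeca-2,8,10-trienal
Product: 14 (1S,2S,4aR,5S,6S,8aS)-6-[(tert-butyldimethylsilyl)oxy]-1,2,4a,5-tetramethyl-1,2,4a,5,6,7,8,8a-octahydronaphthalene-1-carbaldehyde
Conditions: Me2AlCl (1.5 equiv, promoter), CH2Cl2, −78 → −20 °C
Reagents that add atoms: none
Why: Me2AlCl binds the formyl oxygen and lowers the enal LUMO, so the (E)-2-methyl-2-enal (C9=C10) and the (E,E)-diene (C5=C6–C7=C8) should undergo a concerted, asynchronous intramolecular Diels–Alder reaction (type 1, tether C1–C4); the closest known reaction type is the Lewis-acid-promoted cyclisation of 2,8,10-trienals to trans-fused octalin carbaldehydes. Ring B is closed as the cycloadduct cyclohexene by the C5–C10 and C8–C9 bonds, and ring A is closed in the same event as the six-membered tether ring by the C5–C10 bond through a chair-like tether. Both components add suprafacially, so the (E)-enal fixes the C9 methyl trans to H-10 and the (E,E)-diene fixes the C8 methyl cis to C4 on C5. The endo-formyl transition state (tether exo), favoured by the Lewis acid, gives the trans ring fusion with CHO, H-10, the C8 methyl and C4 on one face and the C5 and C9 methyls on the other. The absolute sense comes from the syn C3/C4 pair: only one diene face lets the silyloxy group and the C4 methyl both sit equatorial with H-4 eclipsing the diene (minimal allylic strain), whereas the other face would force both axial against the C5 methyl. The step needs endo over exo and one π-face out of two, and these are secured by Lewis-acid activation, the fixed alkene geometries and the two tether stereocentres.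

**Step 10**
Reactants: 14 (1S,2S,4aR,5S,6S,8aS)-6-[(tert-butyldimethylsilyl)oxy]-1,2,4a,5-tetramethyl-1,2,4a,5,6,7,8,8a-octahydronaphthalene-1-carbaldehyde
Product: 15 [(1S,2S,4aR,5S,6S,8aS)-6-[(tert-butyldimethylsilyl)oxy]-1,2,4a,5-tetramethyl-1,2,4a,5,6,7,8,8a-octahydronaphthalen-1-yl]methanol
Conditions: NaBH4, MeOH, 0 °C
Reagents that add atoms: none
Why: Borohydride reduction of the non-enolisable aldehyde on quaternary C9 should give the primary alcohol without touching any stereocentre.

**Step 11**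
Reactants: 15 [(1S,2S,4aR,5S,6S,8aS)-6-[(tert-butyldimethylsilyl)oxy]-1,2,4a,5-tetramethyl-1,2,4a,5,6,7,8,8a-octahydronaphthalen-1-yl]methanol
Product: 16 [(1S,2S,4aR,5S,6S,8aS)-6-[(tert-butyldimethylsilyl)oxy]-1,2,4a,5-tetramethyldecahydronaphthalen-1-yl]methanol
Conditions: H2 (1 atm), PtO2, EtOAc, rt
Reagents that add atoms: none
Why: Catalytic hydrogenation of the only C=C creates no stereocentre; platinum is chosen over palladium to suppress migration of the double bond toward C8, and the step is placed before the coumarin is attached.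

**Step 12**
Reactants: 16 [(1S,2S,4aR,5S,6S,8aS)-6-[(tert-butyldimethylsilyl)oxy]-1,2,4a,5-tetramethyldecahydronaphthalen-1-yl]methanol
Product: 17 [(1S,2S,4aR,5S,6S,8aS)-6-[(tert-butyldimethylsilyl)oxy]-1,2,4a,5-tetramethyldecahydronaphthalen-1-yl]methyl trifluoromethanesulfonate
Conditions: Tf2O, pyridine, CH2Cl2, −40 → 0 °C
Reagents that add atoms: trifluoromethanesulfonic anhydride, O=S(=O)(OS(=O)(=O)C(F)(F)F)C(F)(F)F
Why: Triflation of the primary neopentyl alcohol gives the most reactive sulfonate, and C9 carries no hydrogen, so elimination cannot occur.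

**Step 13**
Reactants: 17 [(1S,2S,4aR,5S,6S,8aS)-6-[(tert-butyldimethylsilyl)oxy]-1,2,4a,5-tetramethyldecahydronaphthalen-1-yl]methyl trifluoromethanesulfonate; 18 isofraxidin (7-hydroxy-6,8-dimethoxy-2H-chromen-2-one)
Product: 19 7-{[(1S,2S,4aR,5S,6S,8aS)-6-[(tert-butyldimethylsilyl)oxy]-1,2,4a,5-tetramethyldecahydronaphthalen-1-yl]methoxy}-6,8-dimethoxy-2H-chromen-2-one
Conditions: Cs2CO3, DMF, 25 → 50 °C
Reagents that add atoms: none
Why: Williamson ether synthesis: SN2 displacement of the primary triflate by the caesium phenoxide in a dipolar aprotic solvent should form the O–C11 bond, and the lactone is stable to carbonate in dry DMF.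

**Step 14**
Reactants: 19 7-{[(1S,2S,4aR,5S,6S,8aS)-6-[(tert-butyldimethylsilyl)oxy]-1,2,4a,5-tetramethyldecahydronaphthalen-1-yl]methoxy}-6,8-dimethoxy-2H-chromen-2-one
Product: 20 7-{[(1S,2S,4aR,5S,6S,8aS)-6-hydroxy-1,2,4a,5-tetramethyldecahydronaphthalen-1-yl]methoxy}-6,8-dimethoxy-2H-chromen-2-one
Conditions: HF·pyridine, THF, 25 → 40 °C
Reagents that add atoms: none
Why: Acidic fluoride desilylation should free the C3 alcohol without opening the coumarin lactone, which a basic fluoride source could attack.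

**Step 15**
Reactants: 20 7-{[(1S,2S,4aR,5S,6S,8aS)-6-hydroxy-1,2,4a,5-tetramethyldecahydronaphthalen-1-yl]methoxy}-6,8-dimethoxy-2H-chromen-2-one
Product: 21 7-{[(1S,2S,4aR,5S,8aS)-1,2,4a,5-tetramethyl-6-oxodecahydronaphthalen-1-yl]methoxy}-6,8-dimethoxy-2H-chromen-2-one (CNP0225022.2)
Conditions: Dess–Martin periodinane, NaHCO3, CH2Cl2, rt
Reagents that add atoms: none
Why: Dess–Martin oxidation of the secondary alcohol gives the C3 ketone; the C4 methyl is already equatorial, the thermodynamically preferred position next to the ketone, so no epimerisation is expected.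

**Compound list**

1 | but-3-yn-2-ol (one enantiomer; hand of 1–3 not drawn) | CC(O)C#C | starting material
2 | but-3-yn-2-yl methanesulfonate | CC(OS(C)(=O)=O)C#C | intermediate
3 | buta-1,2-dien-1-yl(tributyl)stannane | CC([H])=C=C([H])[Sn](CCCC)(CCCC)CCCC | intermediate
4 | 4-[(tert-butyldimethylsilyl)oxy]butanal | CC(C)(C)[Si](C)(C)OCCCC=O | starting material
5 | (4S,5S)-1-[(tert-butyldimethylsilyl)oxy]-5-methylhept-6-yn-4-ol | CC(C)(C)[Si](C)(C)OCCC[C@H](O)[C@@H](C)C#C | intermediate
6 | (4S,5S)-1,4-bis[(tert-butyldimethylsilyl)oxy]-5-methylhept-6-yne | CC(C)(C)[Si](C)(C)OCCC[C@H](O[Si](C)(C)C(C)(C)C)[C@@H](C)C#C | intermediate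
7 | (E)-1-bromoprop-1-ene | C/C=C/Br | starting material
8 | [(1E,3S,4S)-4,7-bis[(tert-butyldimethylsilyl)oxy]-2,3-dimethylhept-1-en-1-yl]dimethylalane | CC(C)(C)[Si](C)(C)OCCC[C@H](O[Si](C)(C)C(C)(C)C)[C@@H](C)/C(C)=C/[Al](C)C | intermediate
9 | (4S,5S,6E,8E)-1,4-bis[(tert-butyldimethylsilyl)oxy]-5,6-dimethyldeca-6,8-diene | CC(C)(C)[Si](C)(C)OCCC[C@H](O[Si](C)(C)C(C)(C)C)[C@@H](C)/C(C)=C/C=C/C | intermediate
10 | (4S,5S,6E,8E)-4-[(tert-butyldimethylsilyl)oxy]-5,6-dimethyldeca-6,8-dien-1-ol | OCCC[C@H](O[Si](C)(C)C(C)(C)C)[C@@H](C)/C(C)=C/C=C/C | intermediate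
11 | (4S,5S,6E,8E)-4-[(tert-butyldimethylsilyl)oxy]-5,6-dimethyldeca-6,8-dienal | O=CCC[C@H](O[Si](C)(C)C(C)(C)C)[C@@H](C)/C(C)=C/C=C/C | intermediate
12 | 2-(triphenylphosphoranylidene)propanal | CC(C=O)=P(c1ccccc1)(c1ccccc1)c1ccccc1 | starting material
13 | (2E,6S,7S,8E,10E)-6-[(tert-butyldimethylsilyl)oxy]-2,7,8-trimethyldodeca-2,8,10-trienal | O=C/C(C)=C/CC[C@H](O[Si](C)(C)C(C)(C)C)[C@@H](C)/C(C)=C/C=C/C | intermediate
14 | (1S,2S,4aR,5S,6S,8aS)-6-[(tert-butyldimethylsilyl)oxy]-1,2,4a,5-tetramethyl-1,2,4a,5,6,7,8,8a-octahydronaphthalene-1-carbaldehyde | O=C[C@]1(C)[C@H]2CC[C@H](O[Si](C)(C)C(C)(C)C)[C@@H](C)[C@]2(C)C=C[C@@H]1C | intermediate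
15 | [(1S,2S,4aR,5S,6S,8aS)-6-[(tert-butyldimethylsilyl)oxy]-1,2,4a,5-tetramethyl-1,2,4a,5,6,7,8,8a-octahydronaphthalen-1-yl]methanol | OC[C@]1(C)[C@H]2CC[C@H](O[Si](C)(C)C(C)(C)C)[C@@H](C)[C@]2(C)C=C[C@@H]1C | intermediate
16 | [(1S,2S,4aR,5S,6S,8aS)-6-[(tert-butyldimethylsilyl)oxy]-1,2,4a,5-tetramethyldecahydronaphthalen-1-yl]methanol | OC[C@]1(C)[C@H]2CC[C@H](O[Si](C)(C)C(C)(C)C)[C@@H](C)[C@]2(C)CC[C@@H]1C | intermediate
17 | [(1S,2S,4aR,5S,6S,8aS)-6-[(tert-butyldimethylsilyl)oxy]-1,2,4a,5-tetramethyldecahydronaphthalen-1-yl]methyl trifluoromethanesulfonate | FC(F)(F)S(=O)(=O)OC[C@]1(C)[C@H]2CC[C@H](O[Si](C)(C)C(C)(C)C)[C@@H](C)[C@]2(C)CC[C@@H]1C | intermediate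
18 | isofraxidin (7-hydroxy-6,8-dimethoxy-2H-chromen-2-one) | COc1cc2ccc(=O)oc2c(OC)c1O | starting material
19 | 7-{[(1S,2S,4aR,5S,6S,8aS)-6-[(tert-butyldimethylsilyl)oxy]-1,2,4a,5-tetramethyldecahydronaphthalen-1-yl]methoxy}-6,8-dimethoxy-2H-chromen-2-one | COc1cc2ccc(=O)oc2c(OC)c1OC[C@]1(C)[C@H]2CC[C@H](O[Si](C)(C)C(C)(C)C)[C@@H](C)[C@]2(C)CC[C@@H]1C | intermediate
20 | 7-{[(1S,2S,4aR,5S,6S,8aS)-6-hydroxy-1,2,4a,5-tetramethyldecahydronaphthalen-1-yl]methoxy}-6,8-dimethoxy-2H-chromen-2-one | COc1cc2ccc(=O)oc2c(OC)c1OC[C@]1(C)[C@H]2CC[C@H](O)[C@@H](C)[C@]2(C)CC[C@@H]1C | intermediate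
21 | 7-{[(1S,2S,4aR,5S,8aS)-1,2,4a,5-tetramethyl-6-oxodecahydronaphthalen-1-yl]methoxy}-6,8-dimethoxy-2H-chromen-2-one | COc1cc2ccc(=O)oc2c(OC)c1OC[C@]1(C)[C@H]2CCC(=O)[C@@H](C)[C@]2(C)CC[C@@H]1C | target

**Step count and risks**

Total step count: 15. Longest linear sequence: 15 steps (1 → 21).

The three steps most likely to fail:

Step 9 (key cycloaddition). The fully substituted diene terminus C5 may bond so slowly that Lewis-acid-induced isomerisation or oligomerisation of the diene, or the exo (cis-fused) pathway, competes. The fallback changes the dienophile from a Lewis-acid complex to a discrete cation. It sets out from 13, which would be acetalised (1,2-bis(trimethylsilyloxy)ethane, cat. TMSOTf, CH2Cl2, −78 °C) to 2-[(2E,6S,7S,8E,10E)-6-[(tert-butyldimethylsilyl)oxy]-7,8-dimethyldodeca-2,8,10-trien-2-yl]-1,3-dioxolane F1. Catalytic TfOH in CH2Cl2 at −78 °C should open F1 to an alkoxyallyl (2-alkenyl-dioxolanylium) cation, a far stronger dienophile, which undergoes the ionic intramolecular Diels–Alder reaction and recloses to 2-[(1S,2S,4aR,5S,6S,8aS)-6-[(tert-butyldimethylsilyl)oxy]-1,2,4a,5-tetramethyl-1,2,4a,5,6,7,8,8a-octahydronaphthalen-1-yl]-1,3-dioxolane F2. Mild hydrolysis (PPTS, wet acetone) would bring the route back at 14.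

Step 13 (ether formation). Bimolecular displacement at the neopentyl carbon C11 by a phenoxide flanked by two methoxy groups may be slower than ionisation of the triflate with a 1,2-alkyl shift (ring expansion). The fallback forms the aryl–oxygen bond instead of the alkyl–oxygen bond. It sets out from alcohol 16 and from 18, which would be converted (Tf2O, pyridine, CH2Cl2, 0 °C) into 6,8-dimethoxy-2-oxo-2H-chromen-7-yl trifluoromethanesulfonate F3. Palladium-catalysed C–O cross-coupling of 16 with F3 (Pd(OAc)2, tBuBrettPhos, Cs2CO3, toluene, 90 °C) would come back to the route at 19.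

Step 3 (propargylation). The open transition state may give incomplete syn selectivity with an unbranched aldehyde, and the axial-to-central chirality transfer may be partly lost. The fallback builds the same C3/C4 pair by an Evans syn-aldol reaction and sets out from 4. (R)-4-Benzyl-3-propionyloxazolidin-2-one (CCC(=O)N1[C@H](Cc2ccccc2)COC1=O; Bu2BOTf, iPr2NEt, CH2Cl2, −78 → 0 °C, then 4) should give (R)-4-benzyl-3-[(2R,3S)-6-[(tert-butyldimethylsilyl)oxy]-3-hydroxy-2-methylhexanoyl]oxazolidin-2-one F4. Silylation (TBSOTf, 2,6-lutidine) gives (R)-4-benzyl-3-[(2R,3S)-3,6-bis[(tert-butyldimethylsilyl)oxy]-2-methylhexanoyl]oxazolidin-2-one F5. Reductive removal of the auxiliary (LiBH4, THF/MeOH, 0 °C) gives (2S,3S)-3,6-bis[(tert-butyldimethylsilyl)oxy]-2-methylhexan-1-ol F6, and Dess–Martin oxidation gives (2R,3S)-3,6-bis[(tert-butyldimethylsilyl)oxy]-2-methylhexanal F7. Ohira–Bestmann homologation (dimethyl (1-diazo-2-oxopropyl)phosphonate, K2CO3, MeOH, 0 °C) would come back to the route at 6.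

**Further compounds**

F1 | step 9 | 2-[(2E,6S,7S,8E,10E)-6-[(tert-butyldimethylsilyl)oxy]-7,8-dimethyldodeca-2,8,10-trien-2-yl]-1,3-dioxolane | O1CCOC1/C(C)=C/CC[C@H](O[Si](C)(C)C(C)(C)C)[C@@H](C)/C(C)=C/C=C/C
F2 | step 9 | 2-[(1S,2S,4aR,5S,6S,8aS)-6-[(tert-butyldimethylsilyl)oxy]-1,2,4a,5-tetramethyl-1,2,4a,5,6,7,8,8a-octahydronaphthalen-1-yl]-1,3-dioxolane | O3CCOC3[C@]1(C)[C@H]2CC[C@H](O[Si](C)(C)C(C)(C)C)[C@@H](C)[C@]2(C)C=C[C@@H]1C
F3 | step 13 | 6,8-dimethoxy-2-oxo-2H-chromen-7-yl trifluoromethanesulfonate | COc1cc2ccc(=O)oc2c(OC)c1OS(=O)(=O)C(F)(F)F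
F4 | step 3 | (R)-4-benzyl-3-[(2R,3S)-6-[(tert-butyldimethylsilyl)oxy]-3-hydroxy-2-methylhexanoyl]oxazolidin-2-one | CC(C)(C)[Si](C)(C)OCCC[C@H](O)[C@@H](C)C(=O)N1[C@H](Cc2ccccc2)COC1=O
F5 | step 3 | (R)-4-benzyl-3-[(2R,3S)-3,6-bis[(tert-butyldimethylsilyl)oxy]-2-methylhexanoyl]oxazolidin-2-one | CC(C)(C)[Si](C)(C)OCCC[C@H](O[Si](C)(C)C(C)(C)C)[C@@H](C)C(=O)N1[C@H](Cc2ccccc2)COC1=O
F6 | step 3 | (2S,3S)-3,6-bis[(tert-butyldimethylsilyl)oxy]-2-methylhexan-1-ol | CC(C)(C)[Si](C)(C)OCCC[C@H](O[Si](C)(C)C(C)(C)C)[C@@H](C)CO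
F7 | step 3 | (2R,3S)-3,6-bis[(tert-butyldimethylsilyl)oxy]-2-methylhexanal | CC(C)(C)[Si](C)(C)OCCC[C@H](O[Si](C)(C)C(C)(C)C)[C@@H](C)C=O
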